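# Proposed synthesis of CNP0353320.2 by nickel-catalysed alkyne insertion into a prochiral cyclobutanone

## The problem

The target joins C6′ of a 2-methoxy-3,5-dimethyl-4-pyranone to a quaternary carbon, C1, of a 1,3,5-trimethylcyclohexa-2,4-diene. The neighbouring ring carbon C6 carries an (E)-4-oxopent-2-en-2-yl chain, so C6′, C1, C6 and Cα form a run of four crowded carbons. There are two stereocentres, C1 (S) and C6 (S), with the chain and the pyranone cis. C1 has no hydrogen and cannot be corrected later, so it must be set enantioselectively on its own. C6 can then be set from C1, but only through a group on C1 that reaches across to it, because methyl and a carboxyl-derived group are too similar in size for steric control. C6–H is allylic to the diene and γ to the chain enone, so base epimerizes it in the target. In any precursor that has a C5 carbonyl beside an sp2 Cα, the C6 configuration is lost at once. The diene is sensitive to strong acid, oxidants and light, and the methoxypyranone to hard nucleophiles, so the enone has to be released last and without base. The enabling feature is that C5–C6–C1–C2 is the carbon frame of a 3,3-disubstituted cyclobutanone (C5 as carbonyl) whose arms C2 and C6 are enantiotopic, and C3(CH3)–C4H is propyne. Inserting the alkyne into one carbonyl–CH2 bond builds the six-membered ring and makes C1 stereogenic in one act.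

## Retrosynthesis

**Chain enone (19 from 18).** No skeletal bond is cut. The enone of 19 is traced to the tertiary propargylic alcohol 18, which a Meyer–Schuster rearrangement converts by moving oxygen from Cα to Cγ. A ketal or an allylic alcohol of the finished enone would need the trisubstituted E-alkene to be built earlier at a crowded carbon. In 18 the carbinol is sp3, so C6–H stays an ordinary allylic hydrogen through every basic step. The forward reaction must be neutral, leave diene and pyranone alone, and give the E isomer, which is the thermodynamic one (acetyl cis to the small methyl).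

**Pyranone (18 from 17, 16, 15, and from 13 + 14).** The bonds cut are O–CH3, the ring O1′–C2′ bond and C5′–C6′. A finished pyranone cannot be coupled to a quaternary sp3 carbon, so the heterocycle is grown on C1: lactol 13 is the masked C1 aldehyde and keto ester 14 supplies the remaining five carbons. The sequence is aldol addition, oxidation to diketo ester 16, ring closure to 17 and O-methylation. The forward steps need the lactol to react through its aldehyde form, the oxidation to spare the tertiary carbinol, and methylation at the lactone carbonyl oxygen.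

**C5 methyl and the diene (13 from 12, 11, 10).** The C5–CH3 bond is cut to dienyl triflate 12/11, and the triflate to enone 10. Triflation with γ-proton loss turns the C5 carbonyl into a coupling handle and puts both ring double bonds in place in one step. Methyl addition to C5 and dehydration would give no control over where the double bonds end up. The lactone is reduced to lactol 12 before the palladium step, because a tertiary propargylic carboxylate can ionize on zerovalent palladium. The forward triflation must remove a proton from C2, not from C6 or the C3 methyl.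

**C6 and the chain carbons (10 from 7 + 8).** The C6–Cα bond and the lactone C–O bond are cut, giving enone ester 7 and ynone 8. The lactone is how C1 controls C6: only the aldol adduct with the carbinol cis to the ester can close, and the ring then holds C6 while C5 is still a ketone.

- Direct attachment of the finished chain by vinylogous acyl substitution, even delivered from the C1 carboxyl through an enol-ester tether, was set aside. Its product is an ene-1,5-dione that is more acidic at C6 than the starting ketone, so it is deprotonated as it forms and keeps no memory of the delivery.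
- An aldehyde in place of 8 would give a secondary carbinol that needs three more steps and must later be told apart from a second secondary alcohol.

Precursor 7 has one stereocentre and ten carbons. The forward step asks for 1,2- over 1,4-addition, lactonization, and return of the trans adduct by retro-aldol.

**Ring and C1 (7 from 5 + 6).** C4–C5 and C2–C3 are cut, leading to achiral cyclobutanone 5 and propyne 6. An aldol or annulation route to the same enone would need a separate enantioselective event at the quaternary carbon. Here the ring and the stereocentre arise together. The forward reaction must choose one of two enantiotopic ring bonds, place the alkyne CH on the carbonyl carbon, and outrun alkyne oligomerization.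

**Cyclobutanone (5 from 4, 3, 1).** The C1–CH3 bond is cut. Ester enolate methylation with the ketone masked as a ketal leads back to commercial acid 1.

## Roads not taken

**Alternative 1: dearomative alkenylation–methylation.** The cut is at C6–Cα and C1–CH3, leading to arene A1 bound to a Cr(CO)3 fragment. An alkenyllithium would add to an ortho carbon anti to chromium, and a methyl electrophile would then pass through the metal to the ipso carbon, giving ketal A2.

- Merits: it is by far the shortest road. Both stereocentres, their trans methyl/chain relationship and the whole diene come from one operation on a flat arene.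
- Weak points: ortho addition normally needs a coordinating directing group, and the pyranone is itself open to attack by the organolithium. Alkyl groups on chromium usually insert CO before migrating, so acyl transfer, not methyl transfer, is the expected outcome. The absolute configuration would need a chiral ligand to tell apart two mirror-related ortho carbons. Chromium is used stoichiometrically.
- Comparison: this road wins on step count. The chosen plan has one unproven event with a classical replacement; this alternative stacks several unproven events in a single step with no way around them.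

**Alternative 2: Diels–Alder of a siloxydiene with a chiral butenolide.** The cut is at C1–C2 and C5–C6. Siloxydiene A3 adds to butenolide A4 anti to the menthyloxy group; acid work-up gives cis-fused enone lactone A5.

- Merits: both stereocentres, the cis relationship and the absolute configuration come from a cheap auxiliary by a well-understood facial rule. The lactone carbonyl on C1 and the acetal carbon on C6 are useful handles.
- Weak points: the α-methyl butenolide is a poor dienophile and must form a quaternary carbon. A5 carries oxygen at C4, where the target has none, and an sp3 C5, so the ring needs deoxygenation and a new C4=C5 bond. The chain carbon arrives without its methyl, at an aldehyde oxidation level next to an epimerizable centre.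
- Comparison: its stereochemistry is more secure than the chosen plan's. The chosen key step instead delivers oxygen at C5 and methyl at C3 exactly where the diene and the C5 methyl are needed, so fewer corrective steps follow.

**Alternative 3: desymmetrizing amine-catalysed aldol.** The cut is at C3–C4. Diketone A6 would condense under a chiral primary amine to enone A7.

- Merits: the reaction class is known for 4-substituted heptane-2,6-diones, is metal-free, and puts the pyranone in before the ring.
- Weak points: known cases have a hydrogen on the prochiral carbon; discrimination between methyl and a flat pyranone on a quaternary carbon is untested. A6 takes several steps to make. Most seriously, in A7 the chain must enter at C6 cis to the bulky pyranone with no carboxyl left to tether it.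
- Comparison: its key step is closer to precedent than the chosen one. The chosen plan keeps the C1 carboxyl, which is what sets C6.

Key step: step 4

## Route

Assumption on the chemistry: the carbinol carbon of the latent chain (9–13, 15–18), the lactol carbon (12, 13), and the carbinol and CH(CH3) carbons of the keto ester chain (15, 16) form as mixtures of epimers. All of these carbons are sp2 in 19, so the mixtures are carried on and their SMILES leave these centres open.

Step 1
Reactants: 1 3-oxocyclobutane-1-carboxylic acid
Product: 3 methyl 3,3-dimethoxycyclobutane-1-carboxylate, via methyl 3-oxocyclobutane-1-carboxylate 2 (not isolated)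
Conditions: HC(OMe)3, MeOH, TsOH (cat.), reflux
Reagents that add atoms: methanol CO; trimethyl orthoformate COC(OC)OC
Why: Fischer esterification and acid-catalysed ketalization run in one pot, with the orthoformate removing water; the ketal protects the ketone from the base of step 2.

Step 2
Reactants: 3 methyl 3,3-dimethoxycyclobutane-1-carboxylate
Product: 4 methyl 3,3-dimethoxy-1-methylcyclobutane-1-carboxylate
Conditions: LiN(i-Pr)2, THF, −78 °C; MeI, −78 °C to rt
Reagents that add atoms: iodomethane CI
Why: Ester enolate alkylation; the only acidic hydrogen is on C1, and the product keeps its mirror plane, so no stereocentre arises.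

Step 3
Reactants: 4 methyl 3,3-dimethoxy-1-methylcyclobutane-1-carboxylate
Product: 5 methyl 1-methyl-3-oxocyclobutane-1-carboxylate
Conditions: 2 M aq. HCl, THF, rt
Reagents that add atoms: water O
Why: Acid hydrolysis of the dimethyl ketal; the hindered methyl ester is stable to dilute acid at room temperature.

Step 4
Reactants: 5 methyl 1-methyl-3-oxocyclobutane-1-carboxylate; 6 propyne
Product: 7 methyl (1S)-1,3-dimethyl-5-oxocyclohex-3-ene-1-carboxylate
Conditions: Ni(cod)2 (10 mol %), TADDOL-derived dimethylphosphoramidite (20 mol %, enantiomer to be chosen by experiment), propyne added slowly as a toluene solution, toluene, 80 °C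
Reagents that add atoms: none
Why: Proposed new method: zerovalent nickel should couple the strained carbonyl of 5 with propyne by oxidative cyclization to an oxanickelacyclopentene, with the alkyne CH carbon bonded to the carbonyl carbon (new C4–C5 bond) and the methyl-bearing carbon on nickel. β-Carbon elimination then breaks one carbonyl–CH2 bond of the four-membered ring, driven by release of ring strain, to give a seven-membered nickelacycle. C(sp3)–C(sp2) reductive elimination forms C2–C3 and closes the six-membered ring, a formal [4+2] ring expansion. The closest known reaction type is the intermolecular insertion of internal alkynes into 3,3-disubstituted cyclobutanones under Ni(cod)2 with a trialkylphosphine, which is racemic, together with enantioselective intramolecular alkene insertions under nickel with chiral phosphoramidites; a terminal alkyne and an enantioselective intermolecular case are both untested. The only new stereocentre, quaternary C1, is set by the chiral ligand choosing which of the two enantiotopic carbonyl–CH2 bonds is cleaved, with no bond made to C1. Regiochemistry rests on the steric difference between the two alkyne termini (H against CH3), as in nickel-mediated carbonyl–alkyne couplings where the smaller terminus bonds to carbon. Chemoselectivity against alkyne oligomerization rests on keeping propyne scarce by slow addition, and the ester on C1 is a remote spectator with no α-hydrogen.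

Step 5
Reactants: 7 methyl (1S)-1,3-dimethyl-5-oxocyclohex-3-ene-1-carboxylate; 8 pent-3-yn-2-one
Product: 10 (3aR,7aS)-3,6,7a-trimethyl-3-(prop-1-yn-1-yl)-3,3a,7,7a-tetrahydro-2-benzofuran-1,4-dione (cis-fused keto lactone; both C3 epimers), via aldol adduct 9 (not isolated)
Conditions: LiN(i-Pr)2, THF, −78 °C; 8 added cold, −78 to −20 °C; aq. NH4Cl at −20 °C
Reagents that add atoms: none
Why: Aldol addition–lactonization: kinetic deprotonation of the enone at the α′ carbon C6, as with isophorone, then 1,2-addition of the lithium enolate to the electrophilic alkynyl ketone. Only the adduct with the carbinol cis to the ester can close the five-membered lactone, while the trans adduct, a hindered ketone aldolate, returns by retro-aldol, so the ring fusion fixes C6 cis to the C1 carbonyl.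

Step 6
Reactants: 10 cis-fused keto lactone
Product: 11 (3aR,7aS)-3,6,7a-trimethyl-1-oxo-3-(prop-1-yn-1-yl)-1,3,3a,7a-tetrahydro-2-benzofuran-4-yl trifluoromethanesulfonate
Conditions: Tf2O, 2,6-di-tert-butyl-4-methylpyridine, CH2Cl2, 0 °C to rt
Reagents that add atoms: trifluoromethanesulfonic anhydride O=S(=O)(OS(=O)(=O)C(F)(F)F)C(F)(F)F
Why: Dienyl triflate formation: O-triflation of the enone gives a triflyloxyallyl cation, and the hindered base removes a γ-proton from C2 to give the through-conjugated dienyl triflate, as with steroidal 4-en-3-ones. C6–H is a shielded methine, and the absence of an enolate avoids β-elimination of the lactone oxygen, so C6 is untouched.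

Step 7
Reactants: 11 dienyl triflate lactone
Product: 12 (3aR,7aS)-1-hydroxy-3,6,7a-trimethyl-3-(prop-1-yn-1-yl)-1,3,3a,7a-tetrahydro-2-benzofuran-4-yl trifluoromethanesulfonate (lactol)
Conditions: i-Bu2AlH, CH2Cl2, −78 °C; Rochelle salt work-up
Reagents that add atoms: none
Why: Partial reduction of a lactone to a lactol through the aluminium hemiacetal, which is stable at −78 °C. Alkenyl triflate and alkyne are inert to the hydride, and the reduction removes the propargylic carboxylate before palladium is used.

Step 8
Reactants: 12 lactol triflate
Product: 13 (3aR,7aS)-3,4,6,7a-tetramethyl-3-(prop-1-yn-1-yl)-1,3,3a,7a-tetrahydro-2-benzofuran-1-ol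
Conditions: SnMe4, Pd(PPh3)4 (5 mol %), LiCl, DMF, 60 °C
Reagents that add atoms: tetramethylstannane C[Sn](C)(C)C
Why: Stille coupling of an alkenyl triflate; the double bonds stay where the triflate fixed them, and the neutral conditions tolerate the lactol and the internal alkyne.

Step 9
Reactants: 13 methyl diene lactol; 14 methyl 2-methyl-3-oxopentanoate
Product: 15 methyl 5-hydroxy-5-[(1S,6R)-6-(2-hydroxypent-3-yn-2-yl)-1,3,5-trimethylcyclohexa-2,4-dien-1-yl]-2,4-dimethyl-3-oxopentanoate
Conditions: 14, NaH then n-BuLi, THF, 0 °C (dianion, 4 equiv); 13 added at −78 °C, then to 0 °C; aq. NH4Cl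
Reagents that add atoms: none
Why: Aldol addition of a β-keto ester dianion through its γ-carbon. One equivalent deprotonates the lactol, whose open alkoxy aldehyde form has no α-hydrogen and is trapped by the nucleophile.

Step 10
Reactants: 15 diol keto ester
Product: 16 methyl 5-[(1S,6R)-6-(2-hydroxypent-3-yn-2-yl)-1,3,5-trimethylcyclohexa-2,4-dien-1-yl]-2,4-dimethyl-3,5-dioxopentanoate
Conditions: Dess–Martin periodinane, NaHCO3, CH2Cl2, 0 °C to rt
Reagents that add atoms: none
Why: Dess–Martin oxidation of the secondary alcohol to the 1,3-diketone. The tertiary carbinol cannot be oxidized, and the buffer keeps acid from dehydrating a hemiketal between it and the new ketone.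

Step 11
Reactants: 16 diketo ester
Product: 17 4-hydroxy-6-[(1S,6R)-6-(2-hydroxypent-3-yn-2-yl)-1,3,5-trimethylcyclohexa-2,4-dien-1-yl]-3,5-dimethyl-2H-pyran-2-one
Conditions: DBU, toluene, rt to 60 °C; dilute HCl work-up
Reagents that add atoms: none
Why: Base-mediated lactonization of a 3,5-diketo ester: the enolate oxygen of the C1-bound carbonyl attacks the ester and methanol is lost, the standard entry to 4-hydroxy-2-pyranones. Under base the open diketonate, not the hemiketal, is the populated form.

Step 12
Reactants: 17 hydroxypyranone
Product: 18 6-[(1S,6R)-6-(2-hydroxypent-3-yn-2-yl)-1,3,5-trimethylcyclohexa-2,4-dien-1-yl]-2-methoxy-3,5-dimethyl-4H-pyran-4-one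
Conditions: MeOTf, CH2Cl2, 0 °C to rt; aq. NaHCO3
Reagents that add atoms: methyl trifluoromethanesulfonate COS(=O)(=O)C(F)(F)F
Why: O-Methylation of the neutral 4-hydroxy-2-pyranone at its lactone carbonyl oxygen, the most nucleophilic site, gives a 4-hydroxy-2-methoxypyrylium ion that loses a proton to the α-methoxy-γ-pyranone. The hindered tertiary alcohol is alkylated far more slowly.

Step 13
Reactants: 18 propargylic alcohol pyranone
Product: 19 2-methoxy-3,5-dimethyl-6-{(1S,6S)-1,3,5-trimethyl-6-[(2E)-4-oxopent-2-en-2-yl]cyclohexa-2,4-dien-1-yl}-4H-pyran-4-one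
Conditions: Ph3PAuNTf2 (2 mol %), MeOH (1 equiv), toluene, rt
Reagents that add atoms: none
Why: Meyer–Schuster rearrangement: monovalent gold activates the alkyne for a formal 1,3-shift of the hydroxyl, and the resulting allenol tautomerizes to the enone. The E isomer (acetyl cis to methyl) is the thermodynamic product, and without base C6 keeps its configuration; the descriptor changes from R to S only because the CIP priorities change.

## Compound list

1 | 3-oxocyclobutane-1-carboxylic acid | OC(=O)C1CC(=O)C1 | starting material
2 | methyl 3-oxocyclobutane-1-carboxylate | COC(=O)C1CC(=O)C1 | intermediate (not isolated)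
3 | methyl 3,3-dimethoxycyclobutane-1-carboxylate | COC(=O)C1CC(OC)(OC)C1 | intermediate
4 | methyl 3,3-dimethoxy-1-methylcyclobutane-1-carboxylate | COC(=O)C1(C)CC(OC)(OC)C1 | intermediate
5 | methyl 1-methyl-3-oxocyclobutane-1-carboxylate | COC(=O)C1(C)CC(=O)C1 | intermediate
6 | propyne | CC#C | starting material
7 | methyl (1S)-1,3-dimethyl-5-oxocyclohex-3-ene-1-carboxylate | COC(=O)[C@@]1(C)CC(C)=CC(=O)C1 | intermediate
8 | pent-3-yn-2-one | CC#CC(C)=O | starting material
9 | methyl (1S,6R)-6-(2-hydroxypent-3-yn-2-yl)-1,3-dimethyl-5-oxocyclohex-3-ene-1-carboxylate (aldol adduct, present as its lithium alkoxide; carbinol epimers) | COC(=O)[C@@]1(C)CC(C)=CC(=O)[C@H]1C(C)(O)C#CC | intermediate (not isolated)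
10 | (3aR,7aS)-3,6,7a-trimethyl-3-(prop-1-yn-1-yl)-3,3a,7,7a-tetrahydro-2-benzofuran-1,4-dione (cis-fused; C3 epimers) | O=C1[C@@]2(C)CC(C)=CC(=O)[C@H]2C(C)(C#CC)O1 | intermediate
11 | (3aR,7aS)-3,6,7a-trimethyl-1-oxo-3-(prop-1-yn-1-yl)-1,3,3a,7a-tetrahydro-2-benzofuran-4-yl trifluoromethanesulfonate (C3 epimers) | O=C1[C@@]2(C)C=C(C)C=C(OS(=O)(=O)C(F)(F)F)[C@H]2C(C)(C#CC)O1 | intermediate
12 | (3aR,7aS)-1-hydroxy-3,6,7a-trimethyl-3-(prop-1-yn-1-yl)-1,3,3a,7a-tetrahydro-2-benzofuran-4-yl trifluoromethanesulfonate (C1 and C3 epimers) | OC1[C@@]2(C)C=C(C)C=C(OS(=O)(=O)C(F)(F)F)[C@H]2C(C)(C#CC)O1 | intermediate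
13 | (3aR,7aS)-3,4,6,7a-tetramethyl-3-(prop-1-yn-1-yl)-1,3,3a,7a-tetrahydro-2-benzofuran-1-ol (C1 and C3 epimers) | OC1[C@@]2(C)C=C(C)C=C(C)[C@H]2C(C)(C#CC)O1 | intermediate
14 | methyl 2-methyl-3-oxopentanoate | CCC(=O)C(C)C(=O)OC | starting material
15 | methyl 5-hydroxy-5-[(1S,6R)-6-(2-hydroxypent-3-yn-2-yl)-1,3,5-trimethylcyclohexa-2,4-dien-1-yl]-2,4-dimethyl-3-oxopentanoate (chain epimers) | COC(=O)C(C)C(=O)C(C)C(O)[C@@]1(C)C=C(C)C=C(C)[C@H]1C(C)(O)C#CC | intermediate
16 | methyl 5-[(1S,6R)-6-(2-hydroxypent-3-yn-2-yl)-1,3,5-trimethylcyclohexa-2,4-dien-1-yl]-2,4-dimethyl-3,5-dioxopentanoate (chain epimers) | COC(=O)C(C)C(=O)C(C)C(=O)[C@@]1(C)C=C(C)C=C(C)[C@H]1C(C)(O)C#CC | intermediate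
17 | 4-hydroxy-6-[(1S,6R)-6-(2-hydroxypent-3-yn-2-yl)-1,3,5-trimethylcyclohexa-2,4-dien-1-yl]-3,5-dimethyl-2H-pyran-2-one (carbinol epimers) | O=c1oc([C@@]2(C)C=C(C)C=C(C)[C@H]2C(C)(O)C#CC)c(C)c(O)c1C | intermediate
18 | 6-[(1S,6R)-6-(2-hydroxypent-3-yn-2-yl)-1,3,5-trimethylcyclohexa-2,4-dien-1-yl]-2-methoxy-3,5-dimethyl-4H-pyran-4-one (carbinol epimers) | COc1oc([C@@]2(C)C=C(C)C=C(C)[C@H]2C(C)(O)C#CC)c(C)c(=O)c1C | intermediate
19 | 2-methoxy-3,5-dimethyl-6-{(1S,6S)-1,3,5-trimethyl-6-[(2E)-4-oxopent-2-en-2-yl]cyclohexa-2,4-dien-1-yl}-4H-pyran-4-one | COc1oc([C@@]2(C)C=C(C)C=C(C)[C@H]2/C(C)=C/C(C)=O)c(C)c(=O)c1C | target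

## Step count and risks

Total: 13 steps. Longest linear sequence: 13 steps, from 1 to 19; compounds 6, 8 and 14 are commercial and enter directly.

**Step 4 (key step, the one step marked "Proposed new method:").** Oligomerization or cyclotrimerization of propyne at zerovalent nickel may outrun the carbonyl–alkyne coupling. The ligand may discriminate poorly between the two enantiotopic ring bonds, and the alkyne may insert with the wrong orientation. The fallback uses known chemistry and does not branch from a route compound: compounds 1 to 6 are set aside, and it rejoins the route at 7.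

- It begins with commercial 3-methoxy-5-methylbenzoic acid F1. Birch reduction with Li in NH3/THF and trapping of the carboxylate-stabilized anion with MeI gives 3-methoxy-1,5-dimethylcyclohexa-2,5-diene-1-carboxylic acid F2.
- Dilute HCl hydrolyses the enol ether and moves the remaining double bond into conjugation, giving racemic 1,3-dimethyl-5-oxocyclohex-3-ene-1-carboxylic acid F3.
- Crystallization of the salt with one enantiomer of 1-phenylethylamine gives (1S)-1,3-dimethyl-5-oxocyclohex-3-ene-1-carboxylic acid F4. MeI with K2CO3 in DMF then gives 7.
- The price is the loss of half the material in the resolution.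

**Step 5.** Conjugate addition of the enolate to the ynone, or proton transfer between them, may compete with 1,2-addition. The trans adduct may fail to return by retro-aldol, and the lactone may undergo base-induced β-elimination. The fallback sets out from 7 and returns at 13; it builds the chain in stages from an aldehyde, which adds cleanly and irreversibly.

- Enolate of 7 with acetaldehyde, then warming, gives (3aR,7aS)-3,6,7a-trimethyl-3,3a,7,7a-tetrahydro-2-benzofuran-1,4-dione F5. The trans aldol cannot lactonize; it is separated and returned to 7 by base-induced retro-aldol.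
- Triflation as in step 6 gives (3aR,7aS)-3,6,7a-trimethyl-1-oxo-1,3,3a,7a-tetrahydro-2-benzofuran-4-yl trifluoromethanesulfonate F6.
- Stille methylation as in step 8 gives (3aR,7aS)-3,4,6,7a-tetramethyl-3a,7a-dihydro-2-benzofuran-1(3H)-one F7.
- Opening with MeNHOMe·HCl and AlMe3 gives (1S,6R)-6-(1-hydroxyethyl)-N-methoxy-N,1,3,5-tetramethylcyclohexa-2,4-diene-1-carboxamide F8.
- Dess–Martin oxidation gives (1S,6R)-6-acetyl-N-methoxy-N,1,3,5-tetramethylcyclohexa-2,4-diene-1-carboxamide F9.
- MeC≡CMgBr with CeCl3 at −78 °C adds to the ketone, and the alkoxide closes onto the amide to give (3aR,7aS)-3,4,6,7a-tetramethyl-3-(prop-1-yn-1-yl)-3a,7a-dihydro-2-benzofuran-1(3H)-one F10.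
- i-Bu2AlH reduction of F10 gives 13.

**Step 6.** Proton loss from the C3 methyl or from C6 instead of C2 would give regioisomeric dienyl triflates. The fallback sets out from 10 and returns at 11. Isopropenyl acetate with TsOH under equilibrating conditions gives the through-conjugated dienyl acetate, (3aS,7aS)-3,6,7a-trimethyl-1-oxo-3-(prop-1-yn-1-yl)-1,3,3a,7a-tetrahydro-2-benzofuran-4-yl acetate F11. MeLi at −78 °C cleaves the acetate to the regiodefined lithium dienolate, which N-phenylbis(trifluoromethanesulfonimide) traps as 11.

**Step 9.** The lactolate may stay ring-closed, so that the dianion finds no aldehyde and only proton transfer occurs. The fallback sets out from 11 and returns at 16; it works at the lactone oxidation level. Claisen acylation of the dianion of 14 by lactone 11 opens the ring to methyl 5-[(1S,6R)-6-(2-hydroxypent-3-yn-2-yl)-1,3-dimethyl-5-(trifluoromethanesulfonyloxy)cyclohexa-2,4-dien-1-yl]-2,4-dimethyl-3,5-dioxopentanoate F12. Stille methylation with SnMe4, Pd(PPh3)4 and LiCl then gives 16. Steps 7, 8 and 10 are not needed in this variant.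

**Step 13.** Dehydration of the tertiary alcohol to an enyne, activation of the diene by the gold cation, or incomplete E/Z equilibration may compete. The fallback sets out from 18 and returns at 19. Semi-hydrogenation over Pd/CaCO3 poisoned with Pb(OAc)2 and quinoline gives 6-[(1S,6R)-6-[(3Z)-2-hydroxypent-3-en-2-yl]-1,3,5-trimethylcyclohexa-2,4-dien-1-yl]-2-methoxy-3,5-dimethyl-4H-pyran-4-one F13. Pyridinium chlorochromate, (C5H5NH)[CrO3Cl], buffered with NaOAc, effects Babler–Dauben oxidative transposition of this tertiary allylic alcohol to 19.

## Further compounds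

F1 | step 4 | 3-methoxy-5-methylbenzoic acid | COc1cc(C)cc(C(O)=O)c1
F2 | step 4 | 3-methoxy-1,5-dimethylcyclohexa-2,5-diene-1-carboxylic acid | OC(=O)C1(C)C=C(OC)CC(C)=C1
F3 | step 4 | racemic 1,3-dimethyl-5-oxocyclohex-3-ene-1-carboxylic acid | OC(=O)C1(C)CC(C)=CC(=O)C1
F4 | step 4 | (1S)-1,3-dimethyl-5-oxocyclohex-3-ene-1-carboxylic acid | OC(=O)[C@@]1(C)CC(C)=CC(=O)C1
F5 | step 5 | (3aR,7aS)-3,6,7a-trimethyl-3,3a,7,7a-tetrahydro-2-benzofuran-1,4-dione (C3 epimers) | O=C1[C@@]2(C)CC(C)=CC(=O)[C@H]2C(C)O1
F6 | step 5 | (3aR,7aS)-3,6,7a-trimethyl-1-oxo-1,3,3a,7a-tetrahydro-2-benzofuran-4-yl trifluoromethanesulfonate (C3 epimers) | O=C1[C@@]2(C)C=C(C)C=C(OS(=O)(=O)C(F)(F)F)[C@H]2C(C)O1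
F7 | step 5 | (3aR,7aS)-3,4,6,7a-tetramethyl-3a,7a-dihydro-2-benzofuran-1(3H)-one (C3 epimers) | O=C1[C@@]2(C)C=C(C)C=C(C)[C@H]2C(C)O1
F8 | step 5 | (1S,6R)-6-(1-hydroxyethyl)-N-methoxy-N,1,3,5-tetramethylcyclohexa-2,4-diene-1-carboxamide (carbinol epimers) | CON(C)C(=O)[C@@]1(C)C=C(C)C=C(C)[C@H]1C(C)O
F9 | step 5 | (1S,6R)-6-acetyl-N-methoxy-N,1,3,5-tetramethylcyclohexa-2,4-diene-1-carboxamide | CON(C)C(=O)[C@@]1(C)C=C(C)C=C(C)[C@H]1C(C)=O
F10 | step 5 | (3aR,7aS)-3,4,6,7a-tetramethyl-3-(prop-1-yn-1-yl)-3a,7a-dihydro-2-benzofuran-1(3H)-one (C3 epimers) | O=C1[C@@]2(C)C=C(C)C=C(C)[C@H]2C(C)(C#CC)O1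
F11 | step 6 | (3aS,7aS)-3,6,7a-trimethyl-1-oxo-3-(prop-1-yn-1-yl)-1,3,3a,7a-tetrahydro-2-benzofuran-4-yl acetate (C3 epimers) | O=C1[C@@]2(C)C=C(C)C=C(OC(C)=O)[C@H]2C(C)(C#CC)O1
F12 | step 9 | methyl 5-[(1S,6R)-6-(2-hydroxypent-3-yn-2-yl)-1,3-dimethyl-5-(trifluoromethanesulfonyloxy)cyclohexa-2,4-dien-1-yl]-2,4-dimethyl-3,5-dioxopentanoate (chain epimers) | COC(=O)C(C)C(=O)C(C)C(=O)[C@@]1(C)C=C(C)C=C(OS(=O)(=O)C(F)(F)F)[C@H]1C(C)(O)C#CC
F13 | step 13 | 6-[(1S,6R)-6-[(3Z)-2-hydroxypent-3-en-2-yl]-1,3,5-trimethylcyclohexa-2,4-dien-1-yl]-2-methoxy-3,5-dimethyl-4H-pyran-4-one (carbinol epimers) | COc1oc([C@@]2(C)C=C(C)C=C(C)[C@H]2C(C)(O)/C=C\C)c(C)c(=O)c1C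
A1 | alternative 1 | 6-(3,5-dimethylphenyl)-2-methoxy-3,5-dimethyl-4H-pyran-4-one (used bound to Cr(CO)3) | COc1oc(-c2cc(C)cc(C)c2)c(C)c(=O)c1C
A2 | alternative 1 | 2-methoxy-3,5-dimethyl-6-{(1S,6S)-1,3,5-trimethyl-6-[(1E)-1-(2-methyl-1,3-dioxolan-2-yl)prop-1-en-2-yl]cyclohexa-2,4-dien-1-yl}-4H-pyran-4-one | COc1oc([C@@]2(C)C=C(C)C=C(C)[C@H]2/C(C)=C/C3(C)OCCO3)c(C)c(=O)c1C
A3 | alternative 2 | 1-methoxy-2-methyl-3-(trimethylsilyloxy)penta-1,3-diene | COC=C(C)C(O[Si](C)(C)C)=CC
A4 | alternative 2 | (5R)-3-methyl-5-{[(1R,2S,5R)-5-methyl-2-(propan-2-yl)cyclohexyl]oxy}furan-2(5H)-one | O=C1C(C)=C[C@H](O[C@@H]2C[C@H](C)CC[C@H]2C(C)C)O1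
A5 | alternative 2 | cis-fused 3-(menthyloxy)-4,6,7a-trimethyl-3a,4-dihydro-2-benzofuran-1,5(3H,7aH)-dione, configuration as in the SMILES | O=C1[C@@]2(C)C=C(C)C(=O)[C@@H](C)[C@H]2[C@H](O[C@@H]3C[C@H](C)CC[C@H]3C(C)C)O1
A6 | alternative 3 | 4-(6-methoxy-3,5-dimethyl-4-oxo-4H-pyran-2-yl)-4-methylheptane-2,6-dione | COc1oc(C(C)(CC(C)=O)CC(C)=O)c(C)c(=O)c1C
A7 | alternative 3 | 6-[(1S)-1,3-dimethyl-5-oxocyclohex-3-en-1-yl]-2-methoxy-3,5-dimethyl-4H-pyran-4-one | COc1oc([C@@]2(C)CC(C)=CC(=O)C2)c(C)c(=O)c1C
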